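(The runs are calculated from invented constants, and the scatter is random.)

The constants of this catalyst's round are hidden, so I read a single pace from the runs instead.

the same everywhere: gas 0.074 mM (held)

| flask | starting material | free catalyst | remark | time |
|---|---|---|---|---|
| Wednesday's | 1 mM | 130 µM | run made earlier |  |
| Saturday's | 1 mM | 170 µM | run made earlier |  |
| summer | 3.0 mM | 85 µM |  | 0.80 min |
| autumn | 1.0 mM | 85 µM |  | 3.0 min |

| run | time / s | product / % |
|---|---|---|
| Wednesday's | 10.0 | 4 |
| Wednesday's | 15.0 | 9 |
| Wednesday's | 30.0 | 19 |
| Wednesday's | 50.0 | 32 |
| Wednesday's | 60.0 | 42 |
| Wednesday's | 80.0 | 55 |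
| Wednesday's | 120 | 85 |
| Saturday's | 10.0 | 3 |
| Saturday's | 15.0 | 10 |
| Saturday's | 30.0 | 23 |
| Saturday's | 50.0 | 40 |
| Saturday's | 60.0 | 50 |
| Saturday's | 80.0 | 65 |
| Saturday's | 120 | 88 |

(each reading ± 1.5 percentage points)

- at the start none of coupling partner is dissolved
- the analysis behind the earlier runs scatters by 1.5 percentage points, standard deviation
- reactions considered so far: starting material + free catalyst <-> catalyst intermediate A; catalyst intermediate A -> catalyst intermediate B; coupling partner + catalyst intermediate B <-> catalyst intermediate C; catalyst intermediate C -> catalyst intermediate D; catalyst intermediate D <-> free catalyst + product; gas <-> coupling partner; coupling partner + catalyst intermediate C -> spent catalyst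

1. the winner by amount of product, in percent of the starting material charged; "neither" if no more than 2 percentage points parts them (summer / autumn / neither)
2. how much product is there at the end, in percent of the starting material charged: summer
3. how much product is there at the end, in percent of the starting material charged: autumn

Wednesday's product climbs almost straight: 19% at 30.0 s, 55% at 80.0 s, 85% at 120 s. On such a line two times tell the story: the clearing time, which is the charge of starting material divided by pace and catalyst, and the time the flask is given. Their ratio estimates the fraction of the charge turned into product.

I carry the pace, the product made per catalyst per second (the turnover frequency), read at 80.0 s of Wednesday's run as 0.0529 /s. Saturday's reads 0.0478 /s, but Wednesday's catalyst lies nearer to 85 µM.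

For summer, I reckon a clearing time of 667 s against 48 s, a ratio of 7.19%. For autumn, I reckon 222 s against 180 s, a ratio of 80.9%, more than summer's.

The forecast says 7.5% for summer, 80% for autumn and autumn as winner, holding that “the rate is close to zero order in starting material”.

The flasks give 8.45% for summer and 79.6% for autumn, against my 7.19% and 80.9%, and autumn wins.

    starting material + free catalyst ⇌ catalyst intermediate A (K = 64000 /M, k = 34400 /M/s)
    catalyst intermediate A → catalyst intermediate B (k = 0.618 /s)
    coupling partner + catalyst intermediate B ⇌ catalyst intermediate C (K = 1.76 × 10⁵ /M, k = 3890 /M/s)
    catalyst intermediate C → catalyst intermediate D (k = 0.543 /s)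
    catalyst intermediate D ⇌ free catalyst + product (K = 9.97 × 10⁻⁴ M, k = 0.535 /s)
    gas ⇌ coupling partner, rate k6*(csat - [coupling partner]) (kL = 0.181 /s)
    coupling partner + catalyst intermediate C → spent catalyst (k = 879 /M/s)

In summer at 0.800 min, free catalyst has a half-life of 0.0076 s by the forward rate alone of its step to catalyst intermediate A, far shorter than the 1.12 s half-life of catalyst intermediate A by its step to catalyst intermediate B. Free catalyst stands at 0.134% of the catalyst charged at 0.800 min.

The neighbour, summer with 0.75 mM of starting material, has by the same pace a clearing time of 167 s, so a ratio of 28.7%; it gives 33.6%.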